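**Plan**

- Retrosynthetic cuts: C11 aldehyde ← alcohol; enol ether of the side ring (ring D) ← its saturated lactone; C8–C14 ← radical conjugate addition to a 5-alkoxybutenolide; C9–C11 ← methylenation/hydroboration; C3–C4 of ring A ← 1,2-shift; C4–C5 and C1–C10 ← conjugate addition/alkylation of 2-methylcyclohexenone.
- Forward order: ring B is bought; C5 receives isopropenyl and C10 pentenyl; metathesis closes a seven-membered carbocycle (C1, C2, C3, C19, C4, C5, C10); its epoxide contracts to ring A; then (−)-drimenol, the C8–C14 coupling, and ring D last.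
- Enabling feature: C4 of ring A is quaternary, carries a methyl and sits beside the C3 methylene. This is the retron of the 1-methylcycloalkene oxide → 1-methylcycloalkanecarbaldehyde contraction; the extruded carbon C19 stays on C4 and becomes its second methyl.
- Stereochemistry: C5 by ligand-controlled copper catalysis; C10, C9 and C8 relayed from it by substrate control (anti alkylation, α-face hydroboration, α-face radical attack); C14 and C15 from the enantiopure (5S)-menthyloxybutenolide (anti addition, trans acetate).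

Key step: step 6

Remark: spongian-type locants are used (decalin C1–C10, C11 on C9, C12–C16 in ring D, C19 = the carbon that ends as the second C4 methyl). (5S)-5-(d-Menthyloxy)furan-2(5H)-one, the enantiomer of the common l-menthyl reagent, is taken as purchasable.

**Step 1**
Reactants: 1 2-methylcyclohex-2-en-1-one
Product: 3 trimethyl{[(3S)-2-methyl-3-(prop-1-en-2-yl)cyclohex-1-en-1-yl]oxy}silane, via magnesium enolate 2 (not isolated)
Conditions: CH2=C(Me)MgBr, CuBr·SMe2 (5 mol %), Josiphos-type ferrocenyl diphosphine (6 mol %, enantiomer chosen for 3S), TMSCl, 2-MeTHF, −78 °C; Et3N, pentane work-up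
Reagents that add atoms: isopropenylmagnesium bromide, CC(=C)[Mg]Br; chlorotrimethylsilane, C[Si](C)(C)Cl
Why: Copper-catalysed asymmetric conjugate addition to an α-substituted cyclohexenone with silyl trapping of the enolate; the chiral ligand directs the isopropenyl group to one face of C5 and so sets the only catalyst-controlled stereocentre.

**Step 2**
Reactants: 3 trimethyl{[(3S)-2-methyl-3-(prop-1-en-2-yl)cyclohex-1-en-1-yl]oxy}silane
Product: 5 (2S,3S)-2-methyl-2-(pent-4-en-1-yl)-3-(prop-1-en-2-yl)cyclohexan-1-one, via lithium enolate 4 (not isolated)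
Conditions: MeLi, THF, 0 °C; then DMPU, 5-iodopent-1-ene, −78 → 23 °C
Reagents that add atoms: 5-iodopent-1-ene, C=CCCCI
Why: Si–O cleavage gives the regiodefined tetrasubstituted lithium enolate, and enolate alkylation should occur anti to the neighbouring isopropenyl group, which fixes quaternary C10 trans to C5.

**Step 3**
Reactants: 5 (2S,3S)-2-methyl-2-(pent-4-en-1-yl)-3-(prop-1-en-2-yl)cyclohexan-1-one
Product: 7 (2S,3S)-2,6-dimethyl-2-(pent-4-en-1-yl)-3-(prop-1-en-2-yl)cyclohexan-1-one (C6 epimers), via lithium enolate 6 (not isolated)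
Conditions: LDA, THF, −78 °C; MeI, −78 → 0 °C
Reagents that add atoms: iodomethane, CI
Why: Kinetic enolate alkylation at the only enolisable position brings in the future C8 methyl; its configuration is of no consequence because step 8 makes this carbon trigonal.

**Step 4**
Reactants: 7 (2S,3S)-2,6-dimethyl-2-(pent-4-en-1-yl)-3-(prop-1-en-2-yl)cyclohexan-1-one
Product: 8 (4aS,9aS)-2,5,9a-trimethyl-2,3,4,4a,7,8,9,9a-octahydro-1H-benzo[7]annulen-1-one (C2 epimers)
Conditions: second-generation Grubbs catalyst RuCl2(=CHPh)(H2IMes)(PCy3) (5 mol %), toluene (5 mM), 80 °C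
Reagents that add atoms: none
Why: Ring-closing metathesis of the isopropenyl and terminal alkene should close the trans-fused seven-membered ring with its trisubstituted C4=C19 double bond, with loss of ethene as driving force.

**Step 5**
Reactants: 8 (4aS,9aS)-2,5,9a-trimethyl-2,3,4,4a,7,8,9,9a-octahydro-1H-benzo[7]annulen-1-one
Product: 9 the 5,6-epoxide of 8 (C4–C19 epoxide, trans ring fusion retained, epoxide diastereomers)
Conditions: mCPBA, NaHCO3, CH2Cl2, 0 °C
Reagents that add atoms: 3-chloroperoxybenzoic acid, OOC(=O)c1cccc(Cl)c1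
Why: Prilezhaev epoxidation of the electron-rich trisubstituted alkene should be far faster than Baeyer–Villiger attack on the hindered ketone; the epoxide face does not matter for the next step.

**Step 6**
Reactants: 9 the 5,6-epoxide of 8
Product: 10 (4aS,8aS)-1,4a,6-trimethyl-5-oxodecahydronaphthalene-1-carbaldehyde (C1 and C6 epimers)
Conditions: MeAl(OAr)2 (Ar = 4-bromo-2,6-di-tert-butylphenyl, 2.2 equiv, made beforehand), CH2Cl2, −78 → −20 °C
Reagents that add atoms: none
Why: The aluminium Lewis acid binds the epoxide oxygen, the tertiary C4–O bond ionises, and the ring bond C3–C19 of the neighbouring carbinol carbon shifts to C4, so the seven-membered carbocycle contracts to six-membered ring A and C19 appears as the aldehyde on the new quaternary C4 (Meinwald-type epoxide-to-aldehyde rearrangement with 1,2-alkyl shift). The closest known reaction type is the Lewis-acid ring contraction of 1-methylcycloalkene oxides to 1-methylcycloalkanecarbaldehydes with bulky aluminium phenoxides. Ring A is closed by this 1,2-shift (7 → 6 contraction) and not by a cyclisation, while the C4–C5 and C1–C10 bonds and the trans fusion at C5/C10 are carried over untouched. The only new stereocentre is C4, set by migration anti to the breaking C–O bond, and it is erased when step 7 turns CHO into the second methyl. The step needs shift of the ring carbon in preference to hydride shift (which would give the cycloheptanone) or elimination; the bulk of the aluminium reagent, the tertiary cationic character at C4 and the release of seven-ring strain should secure this.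

**Step 7**
Reactants: 10 (4aS,8aS)-1,4a,6-trimethyl-5-oxodecahydronaphthalene-1-carbaldehyde
Product: 12 (4aS,8aS)-2,5,5,8a-tetramethyloctahydronaphthalen-1(2H)-one (C2 epimers), via hydrazone 11 (not isolated)
Conditions: N2H4·H2O (1.2 equiv), EtOH, 23 °C; then KOt-Bu, DMSO, 23 → 60 °C
Reagents that add atoms: none
Why: Wolff–Kishner reduction in its low-temperature hydrazone/KOt-Bu form; the aldehyde should condense selectively because the ketone is flanked by a quaternary and a tertiary carbon, and CHO → CH3 completes the gem-dimethyl group.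

**Step 8**
Reactants: 12 (4aS,8aS)-2,5,5,8a-tetramethyloctahydronaphthalen-1(2H)-one
Product: 14 (4aS,8aS)-2,5,5,8a-tetramethyl-4a,5,6,7,8,8a-hexahydronaphthalen-1(4H)-one, via silyl enol ether 13 (not isolated)
Conditions: LDA, THF, −78 → 0 °C, TMSCl; then Pd(OAc)2 (1.05 equiv), MeCN, 23 °C
Reagents that add atoms: none
Why: Saegusa–Ito oxidation; only C8 can enolise, and β-hydride elimination from the ring methylene should give the conjugated endocyclic 2-methyl enone.

**Step 9**
Reactants: 14 (4aS,8aS)-2,5,5,8a-tetramethyl-4a,5,6,7,8,8a-hexahydronaphthalen-1(4H)-one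
Product: 15 drima-7,9(11)-diene, (4aS,8aS)-2,5,5,8a-tetramethyl-1-methylidene-1,4,4a,5,6,7,8,8a-octahydronaphthalene
Conditions: Ph3PCH3Br, KOt-Bu, toluene, 90 °C
Reagents that add atoms: methyltriphenylphosphonium bromide, C[P+](c1ccccc1)(c1ccccc1)c1ccccc1.[Br-]
Why: Wittig methylenation under conditions used for hindered ketones installs C11 as the exocyclic methylene.

**Step 10**
Reactants: 15 drima-7,9(11)-diene
Product: 17 (−)-drimenol, [(1S,4aS,8aS)-2,5,5,8a-tetramethyl-1,4,4a,5,6,7,8,8a-octahydronaphthalen-1-yl]methanol, via alkylborane 16 (not isolated)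
Conditions: 9-BBN, THF, 0 → 23 °C; then NaOH, H2O2, 0 °C
Reagents that add atoms: hydrogen peroxide, OO
Why: Hydroboration–oxidation; the bulky borane should add only to the terminal 1,1-disubstituted alkene with boron on C11, and hydrogen is delivered to C9 from the α face, opposite the axial C10 methyl, which sets C9.

**Step 11**
Reactants: 17 (−)-drimenol
Product: 18 tert-butyl(diphenyl)silyl ether of drimenol
Conditions: TBDPSCl, imidazole, DMAP (cat.), DMF, 40 °C
Reagents that add atoms: tert-butyl(chloro)diphenylsilane, CC(C)(C)[Si](Cl)(c1ccccc1)c1ccccc1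
Why: Silylation gives an acid-stable protecting group for C11–OH, which would otherwise be acetylated in step 14 or form an internal acetal with C15.

**Step 12**
Reactants: 18 tert-butyl(diphenyl)silyl ether of drimenol; 19 (5S)-5-(d-menthyloxy)furan-2(5H)-one
Product: 20 (4R,5S)-4-[(1R,2R,4aS,8aS)-1-{[tert-butyl(diphenyl)silyl]oxymethyl}-2,5,5,8a-tetramethyldecahydronaphthalen-2-yl]-5-(d-menthyloxy)dihydrofuran-2(3H)-one
Conditions: Fe(acac)3 (30 mol %), PhSiH3, EtOH/(CH2OH)2 5:1, 60 °C
Reagents that add atoms: none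
Why: Hydrogen-atom-transfer-initiated Giese addition (iron hydride, Mukaiyama type): H adds to C7, and the tertiary C8 radical should attack the butenolide β-carbon from its α face (the β face is blocked by the axial C10 methyl) and anti to the menthyloxy group, which sets C8 and C14 and relays C15.

**Step 13**
Reactants: 20 the Giese lactone
Product: 22 (3R,4R,5S)-3-(hydroxymethyl) derivative of 20, via lithium enolate 21 (not isolated)
Conditions: LDA, THF, −78 °C; CH2O (gas, from cracked paraformaldehyde), −78 → −40 °C; NH4Cl aq.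
Reagents that add atoms: formaldehyde, C=O
Why: Aldol reaction of the lactone enolate with formaldehyde introduces C12 at C13, expected trans to the C14 substituent (this centre becomes trigonal in step 15).

**Step 14**
Reactants: 22 the hydroxymethyl lactone
Product: 24 (3R,4R,5S)-5-acetoxy-3-(acetoxymethyl)-4-[(1R,2R,4aS,8aS)-1-{[tert-butyl(diphenyl)silyl]oxymethyl}-2,5,5,8a-tetramethyldecahydronaphthalen-2-yl]dihydrofuran-2(3H)-one, via monoacetate 23 (not isolated)
Conditions: Ac2O, BF3·OEt2 (0.3 equiv), CH2Cl2, −20 → 0 °C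
Reagents that add atoms: acetic anhydride, CC(=O)OC(C)=O
Why: O-Acetylation followed by acetolysis of the menthyl acetal through the C15 oxocarbenium ion, done while no enol ether is present; acetate should enter trans to the bulky C14 substituent.

**Step 15**
Reactants: 24 the diacetate lactone
Product: 27 [(2R,3S)-2-acetoxy-3-[(1R,2R,4aS,8aS)-1-{[tert-butyl(diphenyl)silyl]oxymethyl}-2,5,5,8a-tetramethyldecahydronaphthalen-2-yl]-2,3-dihydrofuran-4-yl]methyl acetate, via lactol 25 (not isolated), via mesylate 26 (not isolated)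
Conditions: disiamylborane (4 equiv), THF, 0 → 23 °C; MeOH, evaporate; then at once MsCl, Et3N, CH2Cl2, −40 → 23 °C
Reagents that add atoms: none
Why: Disiamylborane reduces a lactone to the lactol without touching acetates, and mesylation–elimination of the lactol (glycal-type) can lose only H13, giving the C13=C16 enol ether; the lactol is used at once because ring–chain tautomerism would expel acetate from C15.

**Step 16**
Reactants: 27 the silyl-protected dihydrofuran diacetate
Product: 28 [(2R,3S)-2-acetoxy-3-[(1R,2R,4aS,8aS)-1-(hydroxymethyl)-2,5,5,8a-tetramethyldecahydronaphthalen-2-yl]-2,3-dihydrofuran-4-yl]methyl acetate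
Conditions: TBAF, AcOH (1:1), THF, 23 °C
Reagents that add atoms: none
Why: Fluoride desilylation buffered with acetic acid should leave the acetates, the acetoxy acetal and the enol ether intact.

**Step 17**
Reactants: 28 the C11 alcohol
Product: 29 target, [(2R,3S)-2-acetoxy-3-[(1R,2R,4aS,8aS)-1-formyl-2,5,5,8a-tetramethyldecahydronaphthalen-2-yl]-2,3-dihydrofuran-4-yl]methyl acetate
Conditions: Dess–Martin periodinane, NaHCO3, CH2Cl2, 0 → 23 °C
Reagents that add atoms: none
Why: Dess–Martin oxidation of the hindered primary alcohol under buffered, non-basic conditions should give the aldehyde without epimerising C9 or harming ring D.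

**Compound list**

1 | 2-methylcyclohex-2-en-1-one | CC1=CCCCC1=O | starting material
2 | bromomagnesium (3S)-2-methyl-3-(prop-1-en-2-yl)cyclohex-1-en-1-olate | C1CC[C@@H](C(C)=C)C(C)=C1O[Mg]Br | intermediate
3 | trimethyl{[(3S)-2-methyl-3-(prop-1-en-2-yl)cyclohex-1-en-1-yl]oxy}silane | C1CC[C@@H](C(C)=C)C(C)=C1O[Si](C)(C)C | intermediate
4 | lithium (3S)-2-methyl-3-(prop-1-en-2-yl)cyclohex-1-en-1-olate | C1CC[C@@H](C(C)=C)C(C)=C1O[Li] | intermediate
5 | (2S,3S)-2-methyl-2-(pent-4-en-1-yl)-3-(prop-1-en-2-yl)cyclohexan-1-one | C=CCCC[C@@]1(C)[C@H](C(C)=C)CCCC1=O | intermediate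
6 | lithium enolate of 5 (toward C6) | C=CCCC[C@@]1(C)[C@H](C(C)=C)CCC=C1O[Li] | intermediate
7 | (2S,3S)-2,6-dimethyl-2-(pent-4-en-1-yl)-3-(prop-1-en-2-yl)cyclohexan-1-one (C6 epimers) | C=CCCC[C@@]1(C)[C@H](C(C)=C)CCC(C)C1=O | intermediate
8 | (4aS,9aS)-2,5,9a-trimethyl-2,3,4,4a,7,8,9,9a-octahydro-1H-benzo[7]annulen-1-one (C2 epimers) | CC1=CCCC[C@@]2(C)[C@H]1CCC(C)C2=O | intermediate
9 | 5,6-epoxide of 8 (epoxide diastereomers) | CC12OC1CCC[C@@]3(C)[C@H]2CCC(C)C3=O | intermediate
10 | (4aS,8aS)-1,4a,6-trimethyl-5-oxodecahydronaphthalene-1-carbaldehyde (C1, C6 epimers) | CC1(C=O)CCC[C@@]2(C)[C@H]1CCC(C)C2=O | intermediate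
11 | hydrazone of aldehyde 10 | CC1(C=NN)CCC[C@@]2(C)[C@H]1CCC(C)C2=O | intermediate
12 | (4aS,8aS)-2,5,5,8a-tetramethyloctahydronaphthalen-1(2H)-one (C2 epimers) | CC1(C)CCC[C@@]2(C)[C@H]1CCC(C)C2=O | intermediate
13 | trimethylsilyl enol ether of 12 | CC1(C)CCC[C@@]2(C)[C@H]1CCC(C)=C2O[Si](C)(C)C | intermediate
14 | (4aS,8aS)-2,5,5,8a-tetramethyl-4a,5,6,7,8,8a-hexahydronaphthalen-1(4H)-one | CC1(C)CCC[C@@]2(C)[C@H]1CC=C(C)C2=O | intermediate
15 | drima-7,9(11)-diene | CC1=CC[C@H]2C(C)(C)CCC[C@]2(C)C1=C | intermediate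
16 | B-(drim-7-en-11-yl)-9-borabicyclo[3.3.1]nonane | CC1=CC[C@H]2C(C)(C)CCC[C@]2(C)[C@H]1CB1C2CCCC1CCC2 | intermediate
17 | (−)-drimenol | CC1=CC[C@H]2C(C)(C)CCC[C@]2(C)[C@H]1CO | intermediate
18 | drimenyl tert-butyl(diphenyl)silyl ether | CC1=CC[C@H]2C(C)(C)CCC[C@]2(C)[C@H]1CO[Si](c1ccccc1)(c1ccccc1)C(C)(C)C | intermediate
19 | (5S)-5-{[(1S,2R,5S)-5-methyl-2-(propan-2-yl)cyclohexyl]oxy}furan-2(5H)-one | O=C1C=C[C@@H](O[C@H]2C[C@@H](C)CC[C@@H]2C(C)C)O1 | starting material
20 | (4R,5S)-4-[(1R,2R,4aS,8aS)-1-(silyloxymethyl)-2,5,5,8a-tetramethyldecahydronaphthalen-2-yl]-5-(d-menthyloxy)dihydrofuran-2(3H)-one | O=C1C[C@H]([C@]2(C)CC[C@H]3C(C)(C)CCC[C@]3(C)[C@H]2CO[Si](c2ccccc2)(c2ccccc2)C(C)(C)C)[C@@H](O[C@H]2C[C@@H](C)CC[C@@H]2C(C)C)O1 | intermediate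
21 | lithium enolate of lactone 20 | [Li]OC1=C[C@H]([C@]2(C)CC[C@H]3C(C)(C)CCC[C@]3(C)[C@H]2CO[Si](c2ccccc2)(c2ccccc2)C(C)(C)C)[C@@H](O[C@H]2C[C@@H](C)CC[C@@H]2C(C)C)O1 | intermediate
22 | (3R,4R,5S)-3-(hydroxymethyl) derivative of 20 | O=C1[C@@H](CO)[C@H]([C@]2(C)CC[C@H]3C(C)(C)CCC[C@]3(C)[C@H]2CO[Si](c2ccccc2)(c2ccccc2)C(C)(C)C)[C@@H](O[C@H]2C[C@@H](C)CC[C@@H]2C(C)C)O1 | intermediate
23 | 3-(acetoxymethyl) lactone still carrying the menthyl acetal | O=C1[C@@H](COC(C)=O)[C@H]([C@]2(C)CC[C@H]3C(C)(C)CCC[C@]3(C)[C@H]2CO[Si](c2ccccc2)(c2ccccc2)C(C)(C)C)[C@@H](O[C@H]2C[C@@H](C)CC[C@@H]2C(C)C)O1 | intermediate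
24 | (3R,4R,5S)-5-acetoxy-3-(acetoxymethyl)-4-(decalinyl)dihydrofuran-2(3H)-one | O=C1[C@@H](COC(C)=O)[C@H]([C@]2(C)CC[C@H]3C(C)(C)CCC[C@]3(C)[C@H]2CO[Si](c2ccccc2)(c2ccccc2)C(C)(C)C)[C@@H](OC(C)=O)O1 | intermediate
25 | lactol from 24 (C16 anomers) | OC1[C@@H](COC(C)=O)[C@H]([C@]2(C)CC[C@H]3C(C)(C)CCC[C@]3(C)[C@H]2CO[Si](c2ccccc2)(c2ccccc2)C(C)(C)C)[C@@H](OC(C)=O)O1 | intermediate
26 | mesylate of lactol 25 | CS(=O)(=O)OC1[C@@H](COC(C)=O)[C@H]([C@]2(C)CC[C@H]3C(C)(C)CCC[C@]3(C)[C@H]2CO[Si](c2ccccc2)(c2ccccc2)C(C)(C)C)[C@@H](OC(C)=O)O1 | intermediate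
27 | C11 silyl ether of the target alcohol (2R,3S-dihydrofuran diacetate) | CC(=O)OCC1=CO[C@H](OC(C)=O)[C@H]1[C@]1(C)CC[C@H]2C(C)(C)CCC[C@]2(C)[C@H]1CO[Si](c1ccccc1)(c1ccccc1)C(C)(C)C | intermediate
28 | C11 alcohol corresponding to the target | CC(=O)OCC1=CO[C@H](OC(C)=O)[C@H]1[C@]1(C)CC[C@H]2C(C)(C)CCC[C@]2(C)[C@H]1CO | intermediate
29 | CNP0170308.1 | CC(=O)OCC1=CO[C@H](OC(C)=O)[C@H]1[C@]1(C)CC[C@H]2C(C)(C)CCC[C@]2(C)[C@H]1C=O | target

**Totals**

Total step count: 17. Longest linear sequence: 17 steps (1 → 29); butenolide 19 enters as purchased.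

**Steps most likely to fail**

Step 6 (ring contraction). Hydride shift from C19 or loss of a proton next to the C4 cation may compete with shift of the ring carbon, giving the cycloheptanone or an allylic alcohol instead of ring A. The fallback sets out from 8 and still contracts the seven-membered ring, but through carbonyl chemistry. Ozonolysis (O3, CH2Cl2/MeOH, −78 °C; Me2S) would open the C4=C19 bond to the acetyl aldehyde F1. Piperidinium acetate would then close ring A by enamine aldol condensation of the aldehyde α-carbon C3 onto the methyl ketone, giving the cyclohexene carbaldehyde F2. Conjugate addition of Me2CuLi with TMSCl would install the second C4 methyl to give the aldehyde F3, and decarbonylation with RhCl(PPh3)3 (1 equiv, PhCN, 130 °C) would return to the route at 12.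

Step 12 (radical coupling). Hydrogen-atom transfer to the hindered trisubstituted alkene may be slower than alkene isomerisation or simple reduction, so that the C8 radical is not formed cleanly. The fallback sets out from 18 and generates the same radical from a C8 oxalate. Mukaiyama hydration (Mn(dpm)3 cat., PhSiH3, O2, i-PrOH) would give the tertiary alcohol F4. Acylation with methyl chlorooxoacetate (Et3N, DMAP) would give the methyl oxalate F5, and CsOH in aqueous THF the caesium oxalate F6. Visible-light photoredox decarboxylation (Ir[dF(CF3)ppy]2(dtbbpy)PF6 1 mol %, butenolide 19, DME/DMF, H2O, blue LEDs) would return to the route at 20.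

Step 15 (lactol formation and dehydration). The acetoxy lactol may open and expel acetic acid from C15 before it is mesylated, or a second elimination may aromatise ring D to the furan. The fallback sets out from 22 and keeps the robust menthyl acetal until a selenium leaving group is in place. Silylation (TBSCl, imidazole) would give the C12 silyl ether F7, and DIBAL-H at −78 °C the lactol F8. (PhSe)2 with PBu3 would give the C16 phenylseleno acetal F9. Acetolysis (Ac2O, BF3·OEt2, −20 °C) would then exchange both the menthyl acetal and the silyl ether for acetate to give F10. Oxidation with H2O2/pyridine at 0 °C and selenoxide syn-elimination would return to the route at 27.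

**Further compounds**

F1 | step 6 | (2S,3R)-3-acetyl-2,6-dimethyl-2-(4-oxobutyl)cyclohexan-1-one | O=CCCC[C@@]1(C)[C@H](C(C)=O)CCC(C)C1=O
F2 | step 6 | (4aS,8aS)-1,4a,6-trimethyl-5-oxo-3,4,4a,5,6,7,8,8a-octahydronaphthalene-2-carbaldehyde | CC1=C(C=O)CC[C@@]2(C)[C@H]1CCC(C)C2=O
F3 | step 6 | (4aS,8aS)-1,1,4a,6-tetramethyl-5-oxodecahydronaphthalene-2-carbaldehyde | CC1(C)C(C=O)CC[C@@]2(C)[C@H]1CCC(C)C2=O
F4 | step 12 | drimane-8,11-diol 11-tert-butyl(diphenyl)silyl ether | CC1(O)CC[C@H]2C(C)(C)CCC[C@]2(C)[C@H]1CO[Si](c1ccccc1)(c1ccccc1)C(C)(C)C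
F5 | step 12 | methyl oxalate of tertiary alcohol F4 | COC(=O)C(=O)OC1(C)CC[C@H]2C(C)(C)CCC[C@]2(C)[C@H]1CO[Si](c1ccccc1)(c1ccccc1)C(C)(C)C
F6 | step 12 | caesium oxalate of tertiary alcohol F4 | [Cs+].[O-]C(=O)C(=O)OC1(C)CC[C@H]2C(C)(C)CCC[C@]2(C)[C@H]1CO[Si](c1ccccc1)(c1ccccc1)C(C)(C)C
F7 | step 15 | C12 tert-butyldimethylsilyl ether of lactone 22 | O=C1[C@@H](CO[Si](C)(C)C(C)(C)C)[C@H]([C@]2(C)CC[C@H]3C(C)(C)CCC[C@]3(C)[C@H]2CO[Si](c2ccccc2)(c2ccccc2)C(C)(C)C)[C@@H](O[C@H]2C[C@@H](C)CC[C@@H]2C(C)C)O1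
F8 | step 15 | lactol from F7 (menthyl acetal retained) | OC1[C@@H](CO[Si](C)(C)C(C)(C)C)[C@H]([C@]2(C)CC[C@H]3C(C)(C)CCC[C@]3(C)[C@H]2CO[Si](c2ccccc2)(c2ccccc2)C(C)(C)C)[C@@H](O[C@H]2C[C@@H](C)CC[C@@H]2C(C)C)O1
F9 | step 15 | C16 phenylseleno acetal from F8 | c1ccccc1[Se]C1[C@@H](CO[Si](C)(C)C(C)(C)C)[C@H]([C@]2(C)CC[C@H]3C(C)(C)CCC[C@]3(C)[C@H]2CO[Si](c2ccccc2)(c2ccccc2)C(C)(C)C)[C@@H](O[C@H]2C[C@@H](C)CC[C@@H]2C(C)C)O1
F10 | step 15 | C16 phenylseleno acetal with C15 and C12 acetates | c1ccccc1[Se]C1[C@@H](COC(C)=O)[C@H]([C@]2(C)CC[C@H]3C(C)(C)CCC[C@]3(C)[C@H]2CO[Si](c2ccccc2)(c2ccccc2)C(C)(C)C)[C@@H](OC(C)=O)O1
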